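## The problem

The target is a C40 xanthophyll in which a polyene of eight E double bonds (C9=C10 to C7'=C8') links two different end groups. One end is a cyclohexanol fused through C5 and C6 to a 2,5-dihydrofuran (ring oxygen between C5 and C8, C6=C7 inside the five-membered ring); the other is a 2,6,6-trimethylcyclohex-2-enol. The five stereocentres fall into two sets, C3/C5/C8 and C3'/C6', separated by the whole chain, so each end needs its own source of absolute configuration. Within the bicyclic end C3 and C5 are 1,3 on the same ring, so C3 can control C5, but C8 lies outside that ring and must be set by a reagent. In the other ring C3' and C6' face each other 1,4 across a double bond and steer each other only weakly, so one has to be set stereospecifically and the other by a catalyst. The C8–O bond becomes allylic on both sides once the polyene is attached and ionises with traces of acid, which would scramble C8; the polyene is sensitive to light, oxygen and acid; C6' epimerises whenever a carbonyl sits at C7' or C3'. The feature that opens the bicyclic end to stereocontrol is that the C5–O bond is anti to the C3 hydroxyl while C6 carries a double bond to C7. That double bond can be read as a dehydrated C6 alcohol, and a C5 ether beside a C6 alcohol is what an epoxide on the hydroxyl face of the ring leaves behind when an oxygen on C8 opens it at C5 with inversion.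

## Retrosynthesis

**Protecting groups and C11=C12.** Target 38 is traced to its bis-silyl ether 37, which is cut at C11=C12 into the C15 phosphonium salt 19 (bicyclic end) and the C25 aldehyde 35. This cut puts C8 and all three stereocentres of the bicyclic end into one small fragment. A cut at C15=C15' or C7'=C8' would carry the acid-labile dihydrofuran through more polyene-building steps. C11=C12 is unbranched, so a Z isomer from the Wittig reaction can be corrected by heating. The forward reaction must run under base only.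

**C11'=C12'.** Aldehyde 35 is cut into the C15 phosphonium salt 32 and the symmetrical C10 dialdehyde 33. A symmetrical core used in excess needs no differentiation of its ends, and 33 is an article of commerce. The forward reaction must stop after one olefination.

**C6=C7.** Salt 19 comes from alcohol 17 and ester 16. The C6=C7 bond of 16 is traced to the tertiary C6 alcohol of 15 and, one protecting group earlier, 14. C6 is flanked by two fully substituted carbons, so only C7 can lose hydrogen and the regiochemistry is fixed by structure. The forward step must dehydrate a crowded alcohol without acid.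

**C5–O (key disconnection).** Oxolane 14 is opened at the C5–O bond to the syn-epoxy diol 13. This is preferred to cutting C8–O, which would need a leaving group at a carbinol that later becomes doubly allylic. It is also preferred to cutting C7–C8, which would leave C8 as a prochiral methylene. The precursor loses one ring and one stereocentre. The forward reaction must invert C5 cleanly.

**Epoxide.** Epoxy diol 13 goes back through its C8 silyl ether 12 to the cyclohexenol 11. The epoxide oxygen has to sit on the face of the C3 hydroxyl, which is the face a metal bound to that hydroxyl delivers to. The C8 oxygen is masked (10, 11) so that only one hydroxyl can bind the metal.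

**C7–C8.** Alcohol 9 is traced through ketone 8 to the ene adduct 7, which is cut at C7–C8 into the exocyclic alkene 5 and the C5 aldehyde 6. An allylmetal at C7 would react at C5 instead; the ene reaction of the exocyclic isomer can only form the C7–C8 bond and can only place the ring double bond at C5=C6. C8 is then set on the ketone by catalyst control. The C5 unit arrives with its E double bond and ester in place.

**Ring of the bicyclic end.** Alkene 5 comes by methylenation of ketone 4, the silyl ether of 3. Alcohol 3 is reached from 4-oxoisophorone 1 through dione 2 by two reductions, which set C3.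

**Cyclohexenol end, functional groups.** Salt 32 is traced through alcohol 30 and esters 29 and 28 to the enone 27 and the dienoate 26. The C3' oxygen is introduced late, by allylic oxidation and catalyst-controlled reduction, because no simple chiral precursor carries both C3' and C6'.

**C7'=C8'.** Dienoate 26 is cut into aldehyde 24 and the C5 phosphonate 25. A cut at C9'=C10' from a methyl ketone would leave the geometry of a trisubstituted bond to chance. The forward reaction must not epimerise C6' next to the aldehyde.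

**C6'–C7'.** Aldehyde 24 comes from alcohol 23, whose C6'–C7' bond is traced by a [2,3] shift to the stannylmethyl ether 22 of allylic alcohol 21, made from enone 20. The shift moves the configuration of an easily made carbinol to the hindered C6' and places the double bond at C4'=C5' in the same event.

## Roads not taken

**Alternative 1:** The cut is the C1'–C6' bond of the cyclohexenol ring. In the forward step Fe(acac)3 and PhSiH3 would transfer a hydrogen atom to the 1,1-disubstituted alkene of the acyclic dienyl sulfone A1. The tertiary C1' radical would add 6-exo to C6' and give the ring sulfone A2.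

- Merits: the quaternary carbon and C6' are made together from a chain whose only stereocentre (C3') needs one asymmetric step. The conditions are neutral, and A2 is ready for a Julia olefination at C7'=C8'.
- Weak points: A1 needs a Z trisubstituted C4'=C5' bond. The 1,4 induction from C3' to C6' in a radical transition state is not assured. The iron hydride may also reduce the vinyl sulfone. The plan does nothing for C5 and C8, and a coupling at C7'=C8' would force the bicyclic end to be carried as a C30 aldehyde.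
- Comparison: for the cyclohexenol ring alone this road could be shorter than the eleven steps used below, and if the induction held it would be the better ring synthesis. The chosen plan sets against it a stereospecific transfer to C6' using known reaction types, and a key step that addresses the harder half of the molecule.

**Alternative 2:** The cuts are C7–C8 and C6=C7. Lithiated trimethylsilyldiazomethane would turn the C6 ketone of ether A3 into an alkylidene carbene at C7, which would insert into an allylic C8–H bond to give dihydrofuran A4.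

- Merits: the ring and C6=C7 form in one operation, there is no epoxide and no dehydration, and no acid is used.
- Weak points: the ketone of A3 lies between two fully substituted carbons and resists addition. C8 is a prochiral methylene whose two hydrogens are told apart only by the remote C5 centre. The ether oxygen can capture the carbene as an oxonium ylide and divert it into a [2,3] shift of the allyl group. The tertiary allyl ether at C5 is itself hard to make.
- Comparison: this road is shorter on paper and avoids acid altogether. The chosen plan sets against it a C8 carbinol of defined configuration before ring closure and a C5 configuration relayed from C3.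

**Alternative 3:** The cut is the O–C8 bond. AgNO3, or Ph3PAuCl/AgOTf (monovalent gold), would activate the C7=C8 bond of the allenic tertiary alcohol A5, and the C5 hydroxyl would add to C8 in a 5-endo closure to give dihydrofuran A6.

- Merits: cyclisation of α-hydroxyallenes to 2,5-dihydrofurans is very well precedented and transfers axial to central chirality. C6=C7 arises directly. A5 carries the hydroxylation pattern of the allenic carotenoid end group, for which hydride opening of an alkynyl epoxide is an established entry. A geometric analysis (oxygen entering C8 from the C5 side, in the plane of the C6 substituents) indicates that the R axis leads to 8S.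
- Weak points: A6 is a doubly allylic ether formed in the presence of a Lewis-acidic π-acid. With the electron-rich C9=C10 neighbour of A5, reversible ionisation at C8 or racemisation of the allene before closure could erode the new centre. C8 also rests on a relay of three elements: epoxide face, axis, centre.
- Comparison: in step count (no dehydration, two fewer protecting-group operations) and in precedent for the ring-forming event this road is at least equal to the chosen one and probably ahead. The chosen plan sets against it that C8 is fixed as a carbinol by a catalyst before the ring exists, that the C8–O bond is never made or broken at a cationic centre, and that the closure is run while C9=C10 is an electron-poor enoate. Its price is the dehydration of a crowded tertiary alcohol.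

Key step: step 12

## Route

Assumption: the SMILES is read as (3S,5R,8S,3'R,6'R)-5,8-epoxy-5,8-dihydro-β,ε-carotene-3,3'-diol and carotenoid numbering is used for positions; 1, 6, 20, 25 (sold as an E/Z mixture that converges through its anion) and 33 are taken as purchasable.

Step 1
Reactants: 1 4-oxoisophorone (2,6,6-trimethylcyclohex-2-ene-1,4-dione)
Product: 2 (6R)-2,2,6-trimethylcyclohexane-1,4-dione
Conditions: baker's yeast, sucrose, H2O, 30 °C
Reagents that add atoms: none
Why: Microbial (ene-reductase) reduction of the enedione C=C; the enzyme delivers hydride to one face and should set the methyl-bearing carbon as R, and the fermentation is stopped before carbonyl reduction sets in.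

Step 2
Reactants: 2 (6R)-2,2,6-trimethylcyclohexane-1,4-dione
Product: 3 (4R,6R)-4-hydroxy-2,2,6-trimethylcyclohexan-1-one
Conditions: H2 (1 atm), Raney Ni, MeOH, rt; recrystallisation
Reagents that add atoms: none
Why: Heterogeneous hydrogenation of the unhindered C4 carbonyl (the C1 carbonyl next to the quaternary carbon is inert), with hydrogen expected from the face away from the axial methyl to favour the trans 4R alcohol. The 4S isomer must be removed by crystallisation, since it would become the enantiomeric ring once the methyl-bearing centre is flattened in step 5.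

Step 3
Reactants: 3 (4R,6R)-4-hydroxy-2,2,6-trimethylcyclohexan-1-one
Product: 4 (4R,6R)-4-(tert-butyldimethylsilyloxy)-2,2,6-trimethylcyclohexan-1-one
Conditions: TBSCl, imidazole, DMF, rt
Reagents that add atoms: tert-butyldimethylsilyl chloride, CC(C)(C)[Si](C)(C)Cl
Why: Standard silylation of a secondary alcohol; the ether is γ to the ketone and cannot eliminate.

Step 4
Reactants: 4 (4R,6R)-4-(tert-butyldimethylsilyloxy)-2,2,6-trimethylcyclohexan-1-one
Product: 5 tert-butyldimethyl{[(1R,5R)-3,3,5-trimethyl-4-methylidenecyclohexyl]oxy}silane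
Conditions: Ph3PCH3Br, KOtBu, toluene, 90 °C
Reagents that add atoms: methyltriphenylphosphonium bromide, C[P+](c1ccccc1)(c1ccccc1)c1ccccc1.[Br-]
Why: Wittig methylenation under the hot alkoxide conditions used for hindered ketones; any epimerisation next to the carbonyl is harmless because that centre becomes sp2 in step 5.

Step 5
Reactants: 5 tert-butyldimethyl{[(1R,5R)-3,3,5-trimethyl-4-methylidenecyclohexyl]oxy}silane; 6 ethyl (2E)-3-methyl-4-oxobut-2-enoate
Product: 7 ethyl (2E)-5-[(4R)-4-(tert-butyldimethylsilyloxy)-2,6,6-trimethylcyclohex-1-en-1-yl]-4-hydroxy-3-methylpent-2-enoate (both C4 epimers; C4 is carotenoid C8)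
Conditions: Me2AlCl (1.5 equiv), CH2Cl2, −78 to −20 °C
Reagents that add atoms: none
Why: Lewis acid-promoted carbonyl-ene reaction of a 1,1-disubstituted alkene with an aldehyde forms C7–C8. The only allylic hydrogen is on C5, so the ring double bond can only arrive at C5=C6. C8 is not controlled here and both epimers converge in step 6.

Step 6
Reactants: 7 ethyl (2E)-5-[(4R)-4-(tert-butyldimethylsilyloxy)-2,6,6-trimethylcyclohex-1-en-1-yl]-4-hydroxy-3-methylpent-2-enoate
Product: 8 ethyl (2E)-5-[(4R)-4-(tert-butyldimethylsilyloxy)-2,6,6-trimethylcyclohex-1-en-1-yl]-3-methyl-4-oxopent-2-enoate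
Conditions: Dess–Martin periodinane, NaHCO3, CH2Cl2, 0 °C to rt
Reagents that add atoms: none
Why: Dess–Martin oxidation of the secondary allylic alcohol; the buffered, non-basic medium should keep the C5=C6 bond out of conjugation and the enoate E.

Step 7
Reactants: 8 ethyl (2E)-5-[(4R)-4-(tert-butyldimethylsilyloxy)-2,6,6-trimethylcyclohex-1-en-1-yl]-3-methyl-4-oxopent-2-enoate
Product: 9 ethyl (2E,4S)-5-[(4R)-4-(tert-butyldimethylsilyloxy)-2,6,6-trimethylcyclohex-1-en-1-yl]-4-hydroxy-3-methylpent-2-enoate
Conditions: (R)-2-methyl-CBS-oxazaborolidine (20 mol%), catecholborane, toluene, −78 °C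
Reagents that add atoms: none
Why: Corey–Bakshi–Shibata reduction: the α-branched alkenyl group (C9) acts as the large and the C7 methylene as the small substituent, so the R catalyst should give the 8S carbinol. Catecholborane at low temperature avoids hydroboration and 1,4-reduction.

Step 8
Reactants: 9 ethyl (2E,4S)-5-[(4R)-4-(tert-butyldimethylsilyloxy)-2,6,6-trimethylcyclohex-1-en-1-yl]-4-hydroxy-3-methylpent-2-enoate
Product: 10 ethyl (2E,4S)-4-(tert-butyldiphenylsilyloxy)-5-[(4R)-4-(tert-butyldimethylsilyloxy)-2,6,6-trimethylcyclohex-1-en-1-yl]-3-methylpent-2-enoate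
Conditions: TBDPSCl, imidazole, DMF, rt
Reagents that add atoms: tert-butyldiphenylsilyl chloride, CC(C)(C)[Si](Cl)(c1ccccc1)c1ccccc1
Why: Silylation of the C8 hydroxyl with a group that survives step 9 and keeps this oxygen from binding vanadium in step 10.

Step 9
Reactants: 10 ethyl (2E,4S)-4-(tert-butyldiphenylsilyloxy)-5-[(4R)-4-(tert-butyldimethylsilyloxy)-2,6,6-trimethylcyclohex-1-en-1-yl]-3-methylpent-2-enoate
Product: 11 ethyl (2E,4S)-4-(tert-butyldiphenylsilyloxy)-5-[(4R)-4-hydroxy-2,6,6-trimethylcyclohex-1-en-1-yl]-3-methylpent-2-enoate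
Conditions: PPTS, EtOH, 45 °C
Reagents that add atoms: none
Why: Acid-catalysed solvolysis removes the secondary TBS ether much faster than the TBDPS ether; ethanol as solvent leaves the ethyl ester unchanged.

Step 10
Reactants: 11 ethyl (2E,4S)-4-(tert-butyldiphenylsilyloxy)-5-[(4R)-4-hydroxy-2,6,6-trimethylcyclohex-1-en-1-yl]-3-methylpent-2-enoate
Product: 12 ethyl (2E,4S)-4-(tert-butyldiphenylsilyloxy)-5-[(1R,4S,6S)-4-hydroxy-2,2,6-trimethyl-7-oxabicyclo[4.1.0]heptan-1-yl]-3-methylpent-2-enoate
Conditions: VO(acac)2 (5 mol%), t-BuOOH (decane), CH2Cl2, 0 °C to rt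
Reagents that add atoms: tert-butyl hydroperoxide, CC(C)(C)OO
Why: Vanadium-catalysed epoxidation directed by a homoallylic hydroxyl (cyclohex-3-enol type): the vanadate ester of the C3 hydroxyl delivers the peroxide oxygen to its own face, giving the syn (5S,6R) epoxide. The enoate alkene is electron-poor and has no free hydroxyl beside it.

Step 11
Reactants: 12 ethyl (2E,4S)-4-(tert-butyldiphenylsilyloxy)-5-[(1R,4S,6S)-4-hydroxy-2,2,6-trimethyl-7-oxabicyclo[4.1.0]heptan-1-yl]-3-methylpent-2-enoate
Product: 13 ethyl (2E,4S)-4-hydroxy-5-[(1R,4S,6S)-4-hydroxy-2,2,6-trimethyl-7-oxabicyclo[4.1.0]heptan-1-yl]-3-methylpent-2-enoate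
Conditions: Bu4NF, AcOH, THF, rt
Reagents that add atoms: none
Why: Fluoride desilylation; the acetic acid buffer keeps the freed C8 alkoxide from acting on the enoate or the epoxide.

Step 12
Reactants: 13 ethyl (2E,4S)-4-hydroxy-5-[(1R,4S,6S)-4-hydroxy-2,2,6-trimethyl-7-oxabicyclo[4.1.0]heptan-1-yl]-3-methylpent-2-enoate
Product: 14 ethyl (2E)-3-[(2S,3aR,6S,7aR)-3a,6-dihydroxy-4,4,7a-trimethyloctahydro-1-benzofuran-2-yl]but-2-enoate
Conditions: (+)-camphor-10-sulfonic acid (10 mol%), CH2Cl2, 0 °C
Reagents that add atoms: none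
Why: The acid protonates the epoxide oxygen, and the C8 hydroxyl, held beneath the ring by the C6–C7 bond, attacks the tertiary C5 from the face opposite the epoxide oxygen as the C5–O bond breaks; C5 is inverted and the epoxide oxygen stays on C6 as a tertiary alcohol. The closest known reaction type is the acid-catalysed cyclisation of 3,4-epoxy alcohols to 3-hydroxyoxolanes. The oxolane (O, C5, C6, C7, C8) closes in the 5-endo mode; the 4-exo attack at C6 would give a strained oxetane and is not expected to compete. Because the tether and the new C5–O bond are both anti to the old epoxide, the bicycle is cis-fused. The one new stereocentre, C5 (R), is controlled by the epoxide configuration, which the C3 hydroxyl placed in step 10; C3, C6 and C8 are not touched. The step needs the C8 hydroxyl and not the C3 hydroxyl to act as nucleophile, which the substrate secures because the C3 hydroxyl sits on the epoxide face and cannot reach either epoxide carbon from the rear. It also needs inversion and not a free C5 cation, which the weak acid, the non-polar solvent, the low temperature and the intramolecular nucleophile favour. The C8 carbinol itself should not ionise, since the conjugated ester destabilises the allyl cation.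

Step 13
Reactants: 14 ethyl (2E)-3-[(2S,3aR,6S,7aR)-3a,6-dihydroxy-4,4,7a-trimethyloctahydro-1-benzofuran-2-yl]but-2-enoate
Product: 15 ethyl (2E)-3-[(2S,3aR,6S,7aR)-6-(tert-butyldimethylsilyloxy)-3a-hydroxy-4,4,7a-trimethyloctahydro-1-benzofuran-2-yl]but-2-enoate
Conditions: TBSCl, imidazole, DMF, rt
Reagents that add atoms: tert-butyldimethylsilyl chloride, CC(C)(C)[Si](C)(C)Cl
Why: Silylation of the secondary C3 hydroxyl; the tertiary C6 hydroxyl between two fully substituted carbons should not react.

Step 14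
Reactants: 15 ethyl (2E)-3-[(2S,3aR,6S,7aR)-6-(tert-butyldimethylsilyloxy)-3a-hydroxy-4,4,7a-trimethyloctahydro-1-benzofuran-2-yl]but-2-enoate
Product: 16 ethyl (2E)-3-[(2S,6S,7aR)-6-(tert-butyldimethylsilyloxy)-4,4,7a-trimethyl-2,4,5,6,7,7a-hexahydro-1-benzofuran-2-yl]but-2-enoate
Conditions: Burgess reagent, toluene, 70 °C
Reagents that add atoms: none
Why: Burgess dehydration (syn elimination through the sulfamate ester) of the tertiary alcohol; only C7 carries hydrogen, so C6=C7 is the only alkene possible, and no acid is present to ionise the new allylic ether.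

Step 15
Reactants: 16 ethyl (2E)-3-[(2S,6S,7aR)-6-(tert-butyldimethylsilyloxy)-4,4,7a-trimethyl-2,4,5,6,7,7a-hexahydro-1-benzofuran-2-yl]but-2-enoate
Product: 17 (2E)-3-[(2S,6S,7aR)-6-(tert-butyldimethylsilyloxy)-4,4,7a-trimethyl-2,4,5,6,7,7a-hexahydro-1-benzofuran-2-yl]but-2-en-1-ol
Conditions: i-Bu2AlH, CH2Cl2, −78 °C
Reagents that add atoms: none
Why: 1,2-Reduction of the enoate to the allylic alcohol by the aluminium hydride; the silyl ether and the dihydrofuran are inert.

Step 16
Reactants: 17 (2E)-3-[(2S,6S,7aR)-6-(tert-butyldimethylsilyloxy)-4,4,7a-trimethyl-2,4,5,6,7,7a-hexahydro-1-benzofuran-2-yl]but-2-en-1-ol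
Product: 19 {(2E)-3-[(2S,6S,7aR)-6-(tert-butyldimethylsilyloxy)-4,4,7a-trimethyl-2,4,5,6,7,7a-hexahydro-1-benzofuran-2-yl]but-2-en-1-yl}triphenylphosphonium bromide, via allylic bromide 18 (not isolated)
Conditions: CBr4, PPh3, 2,6-lutidine, CH2Cl2, −20 °C; then PPh3, EtOAc, rt
Reagents that add atoms: carbon tetrabromide, BrC(Br)(Br)Br; triphenylphosphine, c1ccc(cc1)P(c1ccccc1)c1ccccc1
Why: Appel bromination of the primary allylic alcohol followed by SN2 quaternisation of triphenylphosphine; no acid is generated, which protects the doubly allylic C8–O bond.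

Step 17
Reactants: 20 2,4,4-trimethylcyclohex-2-en-1-one
Product: 21 (1S)-2,4,4-trimethylcyclohex-2-en-1-ol
Conditions: (R)-2-methyl-CBS-oxazaborolidine (10 mol%), catecholborane, toluene, −78 °C
Reagents that add atoms: none
Why: Corey–Bakshi–Shibata reduction of an α-methyl enone, a substrate class in which the alkenyl side is reliably the large group; the R catalyst should give the S alcohol.

Step 18
Reactants: 21 (1S)-2,4,4-trimethylcyclohex-2-en-1-ol
Product: 22 tributyl({[(1S)-2,4,4-trimethylcyclohex-2-en-1-yl]oxy}methyl)stannane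
Conditions: KH, Bu3SnCH2I, 18-crown-6 (cat.), THF, 0 °C to rt
Reagents that add atoms: (iodomethyl)tributylstannane, CCCC[Sn](CCCC)(CCCC)CI
Why: Williamson etherification of the potassium alkoxide; the carbinol centre is not involved.

Step 19
Reactants: 22 tributyl({[(1S)-2,4,4-trimethylcyclohex-2-en-1-yl]oxy}methyl)stannane
Product: 23 [(1R)-2,6,6-trimethylcyclohex-2-en-1-yl]methanol
Conditions: n-BuLi, THF, −78 °C
Reagents that add atoms: none
Why: Tin–lithium exchange and [2,3]-Wittig–Still rearrangement: the new C6'–C7' bond forms on the ring face that carried the oxygen, which moves the carbinol configuration to C6' (R) and places the double bond at C4'=C5'.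

Step 20
Reactants: 23 [(1R)-2,6,6-trimethylcyclohex-2-en-1-yl]methanol
Product: 24 (1R)-2,6,6-trimethylcyclohex-2-ene-1-carbaldehyde
Conditions: Dess–Martin periodinane, NaHCO3, CH2Cl2, 0 °C
Reagents that add atoms: none
Why: Buffered Dess–Martin oxidation; the aldehyde is used at once so that C6' neither epimerises nor lets the double bond move into conjugation.

Step 21
Reactants: 24 (1R)-2,6,6-trimethylcyclohex-2-ene-1-carbaldehyde; 25 ethyl (2E)-4-(diethoxyphosphoryl)-3-methylbut-2-enoate
Product: 26 ethyl (2E,4E)-3-methyl-5-[(1R)-2,6,6-trimethylcyclohex-2-en-1-yl]penta-2,4-dienoate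
Conditions: LiN(SiMe3)2, THF, −78 to 0 °C
Reagents that add atoms: none
Why: Horner–Wadsworth–Emmons olefination with a stabilised vinylogous phosphonate anion should give the E C7'=C8' bond and mainly the 2E ester (the minor 2Z isomer is removed by chromatography); the weakly basic anion should leave C6' alone.

Step 22
Reactants: 26 ethyl (2E,4E)-3-methyl-5-[(1R)-2,6,6-trimethylcyclohex-2-en-1-yl]penta-2,4-dienoate
Product: 27 ethyl (2E,4E)-3-methyl-5-[(1R)-2,6,6-trimethyl-4-oxocyclohex-2-en-1-yl]penta-2,4-dienoate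
Conditions: CrO3, 3,5-dimethylpyrazole, CH2Cl2, −20 °C
Reagents that add atoms: chromium trioxide, O=[Cr](=O)=O
Why: Allylic oxidation of the ring methylene (C3') to the enone, as known for rings of the α-ionone type; the methyl on the electron-poor dienoate is deactivated and the shielded C6' hydrogen should be spared.

Step 23
Reactants: 27 ethyl (2E,4E)-3-methyl-5-[(1R)-2,6,6-trimethyl-4-oxocyclohex-2-en-1-yl]penta-2,4-dienoate
Product: 28 ethyl (2E,4E)-5-[(1R,4R)-4-hydroxy-2,6,6-trimethylcyclohex-2-en-1-yl]-3-methylpenta-2,4-dienoate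
Conditions: (S)-2-methyl-CBS-oxazaborolidine (20 mol%), catecholborane, toluene, −78 °C
Reagents that add atoms: none
Why: Corey–Bakshi–Shibata reduction of the ring enone with the C4'=C5' side as the large group; the S catalyst should give the 3'R alcohol (trans to the side chain), and the non-basic conditions should not epimerise C6', which is now γ to the carbonyl.

Step 24
Reactants: 28 ethyl (2E,4E)-5-[(1R,4R)-4-hydroxy-2,6,6-trimethylcyclohex-2-en-1-yl]-3-methylpenta-2,4-dienoate
Product: 29 ethyl (2E,4E)-5-[(1R,4R)-4-(tert-butyldimethylsilyloxy)-2,6,6-trimethylcyclohex-2-en-1-yl]-3-methylpenta-2,4-dienoate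
Conditions: TBSCl, imidazole, DMF, rt
Reagents that add atoms: tert-butyldimethylsilyl chloride, CC(C)(C)[Si](C)(C)Cl
Why: Silylation protects the allylic C3' hydroxyl from bromination in step 26.

Step 25
Reactants: 29 ethyl (2E,4E)-5-[(1R,4R)-4-(tert-butyldimethylsilyloxy)-2,6,6-trimethylcyclohex-2-en-1-yl]-3-methylpenta-2,4-dienoate
Product: 30 (2E,4E)-5-[(1R,4R)-4-(tert-butyldimethylsilyloxy)-2,6,6-trimethylcyclohex-2-en-1-yl]-3-methylpenta-2,4-dien-1-ol
Conditions: i-Bu2AlH, CH2Cl2, −78 °C
Reagents that add atoms: none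
Why: 1,2-Reduction of the dienoate to the dienyl alcohol.

Step 26
Reactants: 30 (2E,4E)-5-[(1R,4R)-4-(tert-butyldimethylsilyloxy)-2,6,6-trimethylcyclohex-2-en-1-yl]-3-methylpenta-2,4-dien-1-ol
Product: 32 {(2E,4E)-5-[(1R,4R)-4-(tert-butyldimethylsilyloxy)-2,6,6-trimethylcyclohex-2-en-1-yl]-3-methylpenta-2,4-dien-1-yl}triphenylphosphonium bromide, via dienyl bromide 31 (not isolated)
Conditions: CBr4, PPh3, 2,6-lutidine, CH2Cl2, −20 °C; then PPh3, EtOAc, rt
Reagents that add atoms: carbon tetrabromide, BrC(Br)(Br)Br; triphenylphosphine, c1ccc(cc1)P(c1ccccc1)c1ccccc1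
Why: Appel bromination and quaternisation as in step 16; neutral conditions spare the allylic silyl ether.

Step 27
Reactants: 32 {(2E,4E)-5-[(1R,4R)-4-(tert-butyldimethylsilyloxy)-2,6,6-trimethylcyclohex-2-en-1-yl]-3-methylpenta-2,4-dien-1-yl}triphenylphosphonium bromide; 33 (2E,4E,6E)-2,7-dimethylocta-2,4,6-trienedial
Product: 35 (2E,4E,6E,8E,10E,12E)-13-[(1R,4R)-4-(tert-butyldimethylsilyloxy)-2,6,6-trimethylcyclohex-2-en-1-yl]-2,7,11-trimethyltrideca-2,4,6,8,10,12-hexaenal, via 8Z isomer 34 (not isolated)
Conditions: NaOMe, MeOH/CH2Cl2, 0 °C to rt (33 in excess); then heptane, 90 °C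
Reagents that add atoms: none
Why: Wittig mono-olefination of the symmetrical dialdehyde used in excess; the semi-stabilised ylide gives the new C11'=C12' bond as an E/Z mixture, and the hindered Z isomer should equilibrate to the all-E aldehyde on heating.

Step 28
Reactants: 19 {(2E)-3-[(2S,6S,7aR)-6-(tert-butyldimethylsilyloxy)-4,4,7a-trimethyl-2,4,5,6,7,7a-hexahydro-1-benzofuran-2-yl]but-2-en-1-yl}triphenylphosphonium bromide; 35 (2E,4E,6E,8E,10E,12E)-13-[(1R,4R)-4-(tert-butyldimethylsilyloxy)-2,6,6-trimethylcyclohex-2-en-1-yl]-2,7,11-trimethyltrideca-2,4,6,8,10,12-hexaenal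
Product: 37 (3S,5R,8S,3'R,6'R)-3,3'-bis(tert-butyldimethylsilyloxy)-5,8-epoxy-5,8-dihydro-β,ε-carotene, via 11Z isomer 36 (not isolated)
Conditions: NaOMe, MeOH/CH2Cl2, 0 °C to rt; then heptane, 90 °C, dark
Reagents that add atoms: none
Why: Wittig olefination joins C11 to C12 under base only, as is done with C15 ylides that carry a 5,6-epoxide; the hindered 11Z isomer should equilibrate thermally to the all-E chain, and C8 is not exposed to acid.

Step 29
Reactants: 37 (3S,5R,8S,3'R,6'R)-3,3'-bis(tert-butyldimethylsilyloxy)-5,8-epoxy-5,8-dihydro-β,ε-carotene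
Product: 38 (3S,5R,8S,3'R,6'R)-5,8-epoxy-5,8-dihydro-β,ε-carotene-3,3'-diol (CNP0219251.2)
Conditions: Bu4NF, THF, rt
Reagents that add atoms: none
Why: Fluoride cleaves both silyl ethers under basic conditions, which the polyene and the doubly allylic ether tolerate; no stereocentre is involved.

## Compound list

1 | 4-oxoisophorone (2,6,6-trimethylcyclohex-2-ene-1,4-dione) | CC1=CC(=O)CC(C)(C)C1=O | starting material
2 | (6R)-2,2,6-trimethylcyclohexane-1,4-dione | C[C@@H]1CC(=O)CC(C)(C)C1=O | intermediate
3 | (4R,6R)-4-hydroxy-2,2,6-trimethylcyclohexan-1-one | C[C@@H]1C[C@@H](O)CC(C)(C)C1=O | intermediate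
4 | (4R,6R)-4-(tert-butyldimethylsilyloxy)-2,2,6-trimethylcyclohexan-1-one | C[C@@H]1C[C@@H](O[Si](C)(C)C(C)(C)C)CC(C)(C)C1=O | intermediate
5 | tert-butyldimethyl{[(1R,5R)-3,3,5-trimethyl-4-methylidenecyclohexyl]oxy}silane | C[C@@H]1C[C@@H](O[Si](C)(C)C(C)(C)C)CC(C)(C)C1=C | intermediate
6 | ethyl (2E)-3-methyl-4-oxobut-2-enoate | CCOC(=O)/C=C(\C)C=O | starting material
7 | ethyl (2E)-5-[(4R)-4-(tert-butyldimethylsilyloxy)-2,6,6-trimethylcyclohex-1-en-1-yl]-4-hydroxy-3-methylpent-2-enoate (both C4 epimers) | CCOC(=O)/C=C(\C)C(O)CC1=C(C)C[C@@H](O[Si](C)(C)C(C)(C)C)CC1(C)C | intermediate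
8 | ethyl (2E)-5-[(4R)-4-(tert-butyldimethylsilyloxy)-2,6,6-trimethylcyclohex-1-en-1-yl]-3-methyl-4-oxopent-2-enoate | CCOC(=O)/C=C(\C)C(=O)CC1=C(C)C[C@@H](O[Si](C)(C)C(C)(C)C)CC1(C)C | intermediate
9 | ethyl (2E,4S)-5-[(4R)-4-(tert-butyldimethylsilyloxy)-2,6,6-trimethylcyclohex-1-en-1-yl]-4-hydroxy-3-methylpent-2-enoate | CCOC(=O)/C=C(\C)[C@@H](O)CC1=C(C)C[C@@H](O[Si](C)(C)C(C)(C)C)CC1(C)C | intermediate
10 | ethyl (2E,4S)-4-(tert-butyldiphenylsilyloxy)-5-[(4R)-4-(tert-butyldimethylsilyloxy)-2,6,6-trimethylcyclohex-1-en-1-yl]-3-methylpent-2-enoate | CCOC(=O)/C=C(\C)[C@@H](O[Si](c1ccccc1)(c1ccccc1)C(C)(C)C)CC1=C(C)C[C@@H](O[Si](C)(C)C(C)(C)C)CC1(C)C | intermediate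
11 | ethyl (2E,4S)-4-(tert-butyldiphenylsilyloxy)-5-[(4R)-4-hydroxy-2,6,6-trimethylcyclohex-1-en-1-yl]-3-methylpent-2-enoate | CCOC(=O)/C=C(\C)[C@@H](O[Si](c1ccccc1)(c1ccccc1)C(C)(C)C)CC1=C(C)C[C@@H](O)CC1(C)C | intermediate
12 | ethyl (2E,4S)-4-(tert-butyldiphenylsilyloxy)-5-[(1R,4S,6S)-4-hydroxy-2,2,6-trimethyl-7-oxabicyclo[4.1.0]heptan-1-yl]-3-methylpent-2-enoate | CCOC(=O)/C=C(\C)[C@@H](O[Si](c1ccccc1)(c1ccccc1)C(C)(C)C)C[C@@]1(O2)C(C)(C)C[C@H](O)C[C@@]12C | intermediate
13 | ethyl (2E,4S)-4-hydroxy-5-[(1R,4S,6S)-4-hydroxy-2,2,6-trimethyl-7-oxabicyclo[4.1.0]heptan-1-yl]-3-methylpent-2-enoate | CCOC(=O)/C=C(\C)[C@@H](O)C[C@@]1(O2)C(C)(C)C[C@H](O)C[C@@]12C | intermediate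
14 | ethyl (2E)-3-[(2S,3aR,6S,7aR)-3a,6-dihydroxy-4,4,7a-trimethyloctahydro-1-benzofuran-2-yl]but-2-enoate | CCOC(=O)/C=C(\C)[C@@H]1C[C@@]2(O)C(C)(C)C[C@H](O)C[C@@]2(C)O1 | intermediate
15 | ethyl (2E)-3-[(2S,3aR,6S,7aR)-6-(tert-butyldimethylsilyloxy)-3a-hydroxy-4,4,7a-trimethyloctahydro-1-benzofuran-2-yl]but-2-enoate | CCOC(=O)/C=C(\C)[C@@H]1C[C@@]2(O)C(C)(C)C[C@H](O[Si](C)(C)C(C)(C)C)C[C@@]2(C)O1 | intermediate
16 | ethyl (2E)-3-[(2S,6S,7aR)-6-(tert-butyldimethylsilyloxy)-4,4,7a-trimethyl-2,4,5,6,7,7a-hexahydro-1-benzofuran-2-yl]but-2-enoate | CCOC(=O)/C=C(\C)[C@@H]1C=C2C(C)(C)C[C@H](O[Si](C)(C)C(C)(C)C)C[C@@]2(C)O1 | intermediate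
17 | (2E)-3-[(2S,6S,7aR)-6-(tert-butyldimethylsilyloxy)-4,4,7a-trimethyl-2,4,5,6,7,7a-hexahydro-1-benzofuran-2-yl]but-2-en-1-ol | OC/C=C(\C)[C@@H]1C=C2C(C)(C)C[C@H](O[Si](C)(C)C(C)(C)C)C[C@@]2(C)O1 | intermediate
18 | (2S,6S,7aR)-2-[(2E)-4-bromobut-2-en-2-yl]-6-(tert-butyldimethylsilyloxy)-4,4,7a-trimethyl-2,4,5,6,7,7a-hexahydro-1-benzofuran | BrC/C=C(\C)[C@@H]1C=C2C(C)(C)C[C@H](O[Si](C)(C)C(C)(C)C)C[C@@]2(C)O1 | intermediate
19 | {(2E)-3-[(2S,6S,7aR)-6-(tert-butyldimethylsilyloxy)-4,4,7a-trimethyl-2,4,5,6,7,7a-hexahydro-1-benzofuran-2-yl]but-2-en-1-yl}triphenylphosphonium bromide | [Br-].c1ccccc1[P+](c1ccccc1)(c1ccccc1)C/C=C(\C)[C@@H]1C=C2C(C)(C)C[C@H](O[Si](C)(C)C(C)(C)C)C[C@@]2(C)O1 | intermediate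
20 | 2,4,4-trimethylcyclohex-2-en-1-one | CC1=CC(C)(C)CCC1=O | starting material
21 | (1S)-2,4,4-trimethylcyclohex-2-en-1-ol | CC1=CC(C)(C)CC[C@@H]1O | intermediate
22 | tributyl({[(1S)-2,4,4-trimethylcyclohex-2-en-1-yl]oxy}methyl)stannane | CCCC[Sn](CCCC)(CCCC)CO[C@H]1CCC(C)(C)C=C1C | intermediate
23 | [(1R)-2,6,6-trimethylcyclohex-2-en-1-yl]methanol | CC1=CCCC(C)(C)[C@H]1CO | intermediate
24 | (1R)-2,6,6-trimethylcyclohex-2-ene-1-carbaldehyde | CC1=CCCC(C)(C)[C@H]1C=O | intermediate
25 | ethyl (2E)-4-(diethoxyphosphoryl)-3-methylbut-2-enoate | CCOC(=O)/C=C(\C)CP(=O)(OCC)OCC | starting material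
26 | ethyl (2E,4E)-3-methyl-5-[(1R)-2,6,6-trimethylcyclohex-2-en-1-yl]penta-2,4-dienoate | CC1=CCCC(C)(C)[C@H]1/C=C/C(C)=C/C(=O)OCC | intermediate
27 | ethyl (2E,4E)-3-methyl-5-[(1R)-2,6,6-trimethyl-4-oxocyclohex-2-en-1-yl]penta-2,4-dienoate | CC1=CC(=O)CC(C)(C)[C@H]1/C=C/C(C)=C/C(=O)OCC | intermediate
28 | ethyl (2E,4E)-5-[(1R,4R)-4-hydroxy-2,6,6-trimethylcyclohex-2-en-1-yl]-3-methylpenta-2,4-dienoate | CC1=C[C@H](O)CC(C)(C)[C@H]1/C=C/C(C)=C/C(=O)OCC | intermediate
29 | ethyl (2E,4E)-5-[(1R,4R)-4-(tert-butyldimethylsilyloxy)-2,6,6-trimethylcyclohex-2-en-1-yl]-3-methylpenta-2,4-dienoate | CC1=C[C@H](O[Si](C)(C)C(C)(C)C)CC(C)(C)[C@H]1/C=C/C(C)=C/C(=O)OCC | intermediate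
30 | (2E,4E)-5-[(1R,4R)-4-(tert-butyldimethylsilyloxy)-2,6,6-trimethylcyclohex-2-en-1-yl]-3-methylpenta-2,4-dien-1-ol | CC1=C[C@H](O[Si](C)(C)C(C)(C)C)CC(C)(C)[C@H]1/C=C/C(C)=C/CO | intermediate
31 | {[(1R,4R)-4-[(1E,3E)-5-bromo-3-methylpenta-1,3-dien-1-yl]-3,5,5-trimethylcyclohex-2-en-1-yl]oxy}(tert-butyl)dimethylsilane | CC1=C[C@H](O[Si](C)(C)C(C)(C)C)CC(C)(C)[C@H]1/C=C/C(C)=C/CBr | intermediate
32 | {(2E,4E)-5-[(1R,4R)-4-(tert-butyldimethylsilyloxy)-2,6,6-trimethylcyclohex-2-en-1-yl]-3-methylpenta-2,4-dien-1-yl}triphenylphosphonium bromide | CC1=C[C@H](O[Si](C)(C)C(C)(C)C)CC(C)(C)[C@H]1/C=C/C(C)=C/C[P+](c1ccccc1)(c1ccccc1)c1ccccc1.[Br-] | intermediate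
33 | (2E,4E,6E)-2,7-dimethylocta-2,4,6-trienedial | O=C/C(C)=C/C=C/C=C(C)/C=O | starting material
34 | (2E,4E,6E,8Z,10E,12E)-13-[(1R,4R)-4-(tert-butyldimethylsilyloxy)-2,6,6-trimethylcyclohex-2-en-1-yl]-2,7,11-trimethyltrideca-2,4,6,8,10,12-hexaenal | CC1=C[C@H](O[Si](C)(C)C(C)(C)C)CC(C)(C)[C@H]1/C=C/C(C)=C/C=C\C(C)=C\C=C\C=C(C)\C=O | intermediate
35 | (2E,4E,6E,8E,10E,12E)-13-[(1R,4R)-4-(tert-butyldimethylsilyloxy)-2,6,6-trimethylcyclohex-2-en-1-yl]-2,7,11-trimethyltrideca-2,4,6,8,10,12-hexaenal | CC1=C[C@H](O[Si](C)(C)C(C)(C)C)CC(C)(C)[C@H]1/C=C/C(C)=C/C=C/C(C)=C/C=C/C=C(C)/C=O | intermediate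
36 | (11Z)-isomer of 37, (3S,5R,8S,11Z,3'R,6'R)-3,3'-bis(tert-butyldimethylsilyloxy)-5,8-epoxy-5,8-dihydro-β,ε-carotene | CC1=C[C@H](O[Si](C)(C)C(C)(C)C)CC(C)(C)[C@H]1/C=C/C(C)=C/C=C/C(C)=C/C=C/C=C(C)/C=C\C=C(/C)[C@@H]1C=C2C(C)(C)C[C@H](O[Si](C)(C)C(C)(C)C)C[C@@]2(C)O1 | intermediate
37 | (3S,5R,8S,3'R,6'R)-3,3'-bis(tert-butyldimethylsilyloxy)-5,8-epoxy-5,8-dihydro-β,ε-carotene (all-E) | CC1=C[C@H](O[Si](C)(C)C(C)(C)C)CC(C)(C)[C@H]1/C=C/C(C)=C/C=C/C(C)=C/C=C/C=C(C)/C=C/C=C(\C)[C@@H]1C=C2C(C)(C)C[C@H](O[Si](C)(C)C(C)(C)C)C[C@@]2(C)O1 | intermediate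
38 | (3S,5R,8S,3'R,6'R)-5,8-epoxy-5,8-dihydro-β,ε-carotene-3,3'-diol (CNP0219251.2) | CC1=C[C@H](O)CC(C)(C)[C@H]1/C=C/C(C)=C/C=C/C(C)=C/C=C/C=C(C)/C=C/C=C(\C)[C@@H]1C=C2C(C)(C)C[C@H](O)C[C@@]2(C)O1 | target

## Step count and least certain steps

Total: 29 steps. Longest linear sequence: 18 steps (steps 1 to 16, then 28 and 29). The cyclohexenol branch (steps 17 to 27) has 11 steps before the junction.

**Step 12 (key step).** The most likely failure is ionisation of the protonated epoxide at C5 before the C8 oxygen has engaged. The cation is tertiary and sits next to a quaternary carbon, so this would open the way to a 1,2-shift with ring contraction or to closure from the wrong face, and C5 would no longer be set by inversion.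

**Step 5.** The alkene may attack the enoate carbon C10 (conjugate ene reaction) instead of the aldehyde carbon, because the aldehyde is part of a doubly activated alkene. A stepwise course through the tertiary cation could also drift into a methyl shift or chloride capture. Fallback: from 5, an ene reaction with ethyl glyoxylate under a BINOL–titanium catalyst ((S)-BINOL, TiCl2(OiPr)2, molecular sieves) gives the α-hydroxy ester F1 with C8 set in the same step. Silylation with TBDPSCl gives the silyl ether F2, i-PrMgCl with MeNH(OMe)·HCl gives the Weinreb amide F3, and MeMgBr gives the methyl ketone F4. Wittig olefination of F4 with Ph3P=CHCO2Et in warm toluene gives the E-enoate 10, where the route is rejoined.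

**Step 14.** The C6 hydroxyl lies between two fully substituted carbons, so sulfamate formation may be slow. The sulfamate may also ionise instead of undergoing syn elimination, with methyl migration from C1 or participation of the ring oxygen. Fallback: from 15, the tertiary alkoxide (NaH, THF) is trapped with CS2 and MeI as the S-methyl xanthate F5. Its thermal syn elimination (Chugaev, toluene, 110 °C) gives 16 without a cationic intermediate.

**Step 23.** Facial selectivity may be poor if the ring's own bias (the C6' substituent and the axial methyl at C1') opposes the catalyst, and enolisation towards C6' would erode that centre. Fallback: from 27, Luche reduction (NaBH4, CeCl3·7H2O, MeOH, −40 °C) gives 28 together with the 3'-epimeric alcohol F6. After separation, F6 is inverted by a Mitsunobu reaction (4-nitrobenzoic acid, PPh3, DIAD) to the 4-nitrobenzoate F7, and ethanolysis (K2CO3, EtOH) returns 28.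

**Step 28.** The ylide of 19 carries part of its charge on C9, next to the C8–O bond, so it may fragment by expelling the ring oxygen before it meets the aldehyde; the precedent with epoxide-bearing ylides makes this unlikely but not excluded. Fallback: reverse the polarity. From 17, MnO2 gives the enal F8. From 35, NaBH4 gives the C25 alcohol F9, which is converted as in step 26 through the bromide F10 into the phosphonium salt F11. Wittig reaction of F11 with F8 (NaOMe, then heating) gives 37, where the route is rejoined.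

## Further compounds

F1 | step 5 | ethyl (2S)-3-[(4R)-4-(tert-butyldimethylsilyloxy)-2,6,6-trimethylcyclohex-1-en-1-yl]-2-hydroxypropanoate | CCOC(=O)[C@@H](O)CC1=C(C)C[C@@H](O[Si](C)(C)C(C)(C)C)CC1(C)C
F2 | step 5 | ethyl (2S)-2-(tert-butyldiphenylsilyloxy)-3-[(4R)-4-(tert-butyldimethylsilyloxy)-2,6,6-trimethylcyclohex-1-en-1-yl]propanoate | CCOC(=O)[C@@H](O[Si](c1ccccc1)(c1ccccc1)C(C)(C)C)CC1=C(C)C[C@@H](O[Si](C)(C)C(C)(C)C)CC1(C)C
F3 | step 5 | (2S)-2-(tert-butyldiphenylsilyloxy)-3-[(4R)-4-(tert-butyldimethylsilyloxy)-2,6,6-trimethylcyclohex-1-en-1-yl]-N-methoxy-N-methylpropanamide | CON(C)C(=O)[C@@H](O[Si](c1ccccc1)(c1ccccc1)C(C)(C)C)CC1=C(C)C[C@@H](O[Si](C)(C)C(C)(C)C)CC1(C)C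
F4 | step 5 | (3S)-3-(tert-butyldiphenylsilyloxy)-4-[(4R)-4-(tert-butyldimethylsilyloxy)-2,6,6-trimethylcyclohex-1-en-1-yl]butan-2-one | CC(=O)[C@@H](O[Si](c1ccccc1)(c1ccccc1)C(C)(C)C)CC1=C(C)C[C@@H](O[Si](C)(C)C(C)(C)C)CC1(C)C
F5 | step 14 | ethyl (2E)-3-[(2S,3aR,6S,7aR)-6-(tert-butyldimethylsilyloxy)-4,4,7a-trimethyl-3a-{[(methylsulfanyl)carbonothioyl]oxy}octahydro-1-benzofuran-2-yl]but-2-enoate | CCOC(=O)/C=C(\C)[C@@H]1C[C@@]2(OC(=S)SC)C(C)(C)C[C@H](O[Si](C)(C)C(C)(C)C)C[C@@]2(C)O1
F6 | step 23 | ethyl (2E,4E)-5-[(1R,4S)-4-hydroxy-2,6,6-trimethylcyclohex-2-en-1-yl]-3-methylpenta-2,4-dienoate | CC1=C[C@@H](O)CC(C)(C)[C@H]1/C=C/C(C)=C/C(=O)OCC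
F7 | step 23 | (1R,4R)-4-[(1E,3E)-5-ethoxy-3-methyl-5-oxopenta-1,3-dien-1-yl]-3,5,5-trimethylcyclohex-2-en-1-yl 4-nitrobenzoate | CC1=C[C@H](OC(=O)c2ccc(cc2)[N+](=O)[O-])CC(C)(C)[C@H]1/C=C/C(C)=C/C(=O)OCC
F8 | step 28 | (2E)-3-[(2S,6S,7aR)-6-(tert-butyldimethylsilyloxy)-4,4,7a-trimethyl-2,4,5,6,7,7a-hexahydro-1-benzofuran-2-yl]but-2-enal | O=C/C=C(\C)[C@@H]1C=C2C(C)(C)C[C@H](O[Si](C)(C)C(C)(C)C)C[C@@]2(C)O1
F9 | step 28 | (2E,4E,6E,8E,10E,12E)-13-[(1R,4R)-4-(tert-butyldimethylsilyloxy)-2,6,6-trimethylcyclohex-2-en-1-yl]-2,7,11-trimethyltrideca-2,4,6,8,10,12-hexaen-1-ol | CC1=C[C@H](O[Si](C)(C)C(C)(C)C)CC(C)(C)[C@H]1/C=C/C(C)=C/C=C/C(C)=C/C=C/C=C(C)/CO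
F10 | step 28 | {[(1R,4R)-4-[(1E,3E,5E,7E,9E,11E)-13-bromo-3,7,12-trimethyltrideca-1,3,5,7,9,11-hexaen-1-yl]-3,5,5-trimethylcyclohex-2-en-1-yl]oxy}(tert-butyl)dimethylsilane | CC1=C[C@H](O[Si](C)(C)C(C)(C)C)CC(C)(C)[C@H]1/C=C/C(C)=C/C=C/C(C)=C/C=C/C=C(C)/CBr
F11 | step 28 | {(2E,4E,6E,8E,10E,12E)-13-[(1R,4R)-4-(tert-butyldimethylsilyloxy)-2,6,6-trimethylcyclohex-2-en-1-yl]-2,7,11-trimethyltrideca-2,4,6,8,10,12-hexaen-1-yl}triphenylphosphonium bromide | CC1=C[C@H](O[Si](C)(C)C(C)(C)C)CC(C)(C)[C@H]1/C=C/C(C)=C/C=C/C(C)=C/C=C/C=C(C)/C[P+](c1ccccc1)(c1ccccc1)c1ccccc1.[Br-]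
A1 | alternative 1 | tert-butyl{[(4R,5Z,7E)-2,6-dimethyl-8-(phenylsulfonyl)octa-1,5,7-trien-4-yl]oxy}dimethylsilane | C=C(C)C[C@@H](O[Si](C)(C)C(C)(C)C)/C=C(C)\C=C\S(=O)(=O)c1ccccc1
A2 | alternative 1 | tert-butyldimethyl{[(1R,4R)-3,5,5-trimethyl-4-[(phenylsulfonyl)methyl]cyclohex-2-en-1-yl]oxy}silane | CC1=C[C@H](O[Si](C)(C)C(C)(C)C)CC(C)(C)[C@H]1CS(=O)(=O)c1ccccc1
A3 | alternative 2 | (2R,4S)-2-{[(2E)-4-(tert-butyldiphenylsilyloxy)-2-methylbut-2-en-1-yl]oxy}-4-(tert-butyldimethylsilyloxy)-2,6,6-trimethylcyclohexan-1-one | CC(C)(C)[Si](OC/C=C(\C)CO[C@]1(C)C[C@@H](O[Si](C)(C)C(C)(C)C)CC(C)(C)C1=O)(c1ccccc1)c1ccccc1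
A4 | alternative 2 | tert-butyl{[(2E)-3-[(2S,6S,7aR)-6-(tert-butyldimethylsilyloxy)-4,4,7a-trimethyl-2,4,5,6,7,7a-hexahydro-1-benzofuran-2-yl]but-2-en-1-yl]oxy}diphenylsilane | CC(C)(C)[Si](OC/C=C(\C)[C@@H]1C=C2C(C)(C)C[C@H](O[Si](C)(C)C(C)(C)C)C[C@@]2(C)O1)(c1ccccc1)c1ccccc1
A5 | alternative 3 | (2E)-5-[(2R,4S)-4-acetoxy-2-hydroxy-2,6,6-trimethylcyclohexylidene]-3-methylpenta-2,4-dien-1-yl acetate with the R allene axis | CC(=O)OC/C=C(\C)C=[C@@]=C1C(C)(C)C[C@H](OC(C)=O)C[C@@]1(C)O
A6 | alternative 3 | (2E)-3-[(2S,6S,7aR)-6-acetoxy-4,4,7a-trimethyl-2,4,5,6,7,7a-hexahydro-1-benzofuran-2-yl]but-2-en-1-yl acetate | CC(=O)OC/C=C(\C)[C@@H]1C=C2C(C)(C)C[C@H](OC(C)=O)C[C@@]2(C)O1
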